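**Retrosynthetic overview**

- The route rests on the lactone ring (O1, C2, C3, C4, C4a, C8a). Without C3 it is the furan ring of a 3-arylbenzofuran, which already holds O1 on C8a beside the ketone-bearing C8 and the oxygenated phenyl group on the future C4.
- Target ⇒ tribenzyl (4S)-dihydrocoumarin (hydrogenolysis) ⇒ 4-arylcoumarin (asymmetric hydrogenation of C3=C4 through the opened acrylate) ⇒ 3-chlorocoumarin (dechlorination) ⇒ 3-chlorobenzopyrylium salt (hydration, oxidation at C2).
- 3-Chlorobenzopyrylium ⇒ 7-acyl-3-arylbenzofuran + dichlorocarbene: C3 is inserted between C2 and C4 (new bonds C2–C3 and C3–C4).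
- Benzofuran ⇒ α-aryloxy ketone (C3–C3a bond by cyclodehydration) ⇒ dibenzylated acylphloroglucinol + α-bromoketone.
- Ring order: the furan ring is closed first, then enlarged to the pyrylium ring, which becomes the lactone; the C4 stereocentre is set in the last step but one.

Key step: step 4

Remark: the sense of induction in step 7 is assumed; the route is written with (2S,3S)-2,3-bis(diphenylphosphino)butane, and the (2R,3R) antipode is used instead if the first run gives the (4R) lactone.

**Route**

Step 1
Reactants: 1 2',4',6'-trihydroxydihydrochalcone [3-phenyl-1-(2,4,6-trihydroxyphenyl)propan-1-one]; 2 benzyl bromide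
Product: 3 1-[2,4-bis(benzyloxy)-6-hydroxyphenyl]-3-phenylpropan-1-one
Conditions: 2 (2.1 equiv), K2CO3 (2.2 equiv), DMF, 0 °C to rt
Reagents that add atoms: benzyl bromide 2, BrCc1ccccc1
Why: Williamson etherification, in which the para phenol and one ortho phenol are alkylated while the last ortho hydroxyl, held in a hydrogen bond to the ketone, is the least nucleophilic and should stay free with two equivalents of bromide, as is general for acylphloroglucinols.

Step 2
Reactants: 3 1-[2,4-bis(benzyloxy)-6-hydroxyphenyl]-3-phenylpropan-1-one; 4 2-bromo-1-[4-(benzyloxy)phenyl]ethanone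
Product: 5 1-[2,4-bis(benzyloxy)-6-{2-[4-(benzyloxy)phenyl]-2-oxoethoxy}phenyl]-3-phenylpropan-1-one
Conditions: 4 (1.1 equiv), K2CO3 (1.5 equiv), DMF, rt
Reagents that add atoms: 2-bromo-1-[4-(benzyloxy)phenyl]ethanone 4, O=C(CBr)c1ccc(OCc2ccccc2)cc1
Why: SN2 O-alkylation (Williamson) of the remaining phenoxide by the very reactive α-bromoketone, run at room temperature with a weak base so that the new phenacyl ether does not undergo intramolecular aldol condensation onto the hindered, electron-rich propanoyl carbonyl.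

Step 3
Reactants: 5 1-[2,4-bis(benzyloxy)-6-{2-[4-(benzyloxy)phenyl]-2-oxoethoxy}phenyl]-3-phenylpropan-1-one
Product: 6 1-{4,6-bis(benzyloxy)-3-[4-(benzyloxy)phenyl]-1-benzofuran-7-yl}-3-phenylpropan-1-one
Conditions: Bi(OTf)3 (10 mol %), ClCH2CH2Cl, 50 °C
Reagents that add atoms: none
Why: Lewis-acid cyclodehydration of an α-aryloxy ketone (intramolecular Friedel–Crafts hydroxyalkylation, then loss of water), in which the activated ketone is attacked by the only free ring carbon ortho to the ether oxygen, a position also ortho and para to benzyloxy groups, while the mild catalytic acid should spare the benzyl ethers and avoid 3-aryl to 2-aryl migration.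

Step 4
Reactants: 6 1-{4,6-bis(benzyloxy)-3-[4-(benzyloxy)phenyl]-1-benzofuran-7-yl}-3-phenylpropan-1-one; 7 sodium trichloroacetate
Product: 9 5,7-bis(benzyloxy)-4-[4-(benzyloxy)phenyl]-3-chloro-8-(3-phenylpropanoyl)chromenylium chloride, via dichlorocyclopropane adduct 8 (not isolated)
Conditions: 7 (4 equiv, in portions), anhydrous DME, 85 °C, argon; filtration under argon, evaporation; crude 9 used at once
Reagents that add atoms: sodium trichloroacetate 7, [Na+].[O-]C(=O)C(Cl)(Cl)Cl
Why: Proposed new method: heating Cl3CCO2Na releases CO2 and the trichloromethyl anion, which sheds chloride to give free dichlorocarbene without any base; the electrophilic carbene adds across C2=C3 of 6 to give the gem-dichlorocyclopropane 8, whose bond between the former C2 and C3 then breaks in a disrotatory cyclopropyl-to-allyl opening as the endo chloride leaves, assisted by the lone pair of O1 and by the electron-rich aryl group, so that the carbene carbon becomes C3 of the aromatic 1-benzopyrylium cation 9. The closest known reactions are the Ciamician–Dennstedt ring expansion of pyrroles and indoles with dihalocarbenes and the dichlorocarbene expansion of indenes to 2-chloronaphthalenes; carbon insertion into a benzofuran with this oxygenation and a 7-acyl group, stopped at the pyrylium salt, is not established. The six-membered pyrylium ring is formed by enlargement of the furan ring (a [2+1] cycloaddition followed by electrocyclic opening of the fused cyclopropane) and not by cyclisation of a chain, so the new bonds are C2–C3 and C3–C4 and the old bond between the two furan carbons is the one given up. No stereocentre survives, since both ring-fusion carbons of racemic 8 become sp2 centres in 9. The step needs chemoselectivity for the furan double bond over the benzyloxy-substituted benzene rings, the benzylic C–H bonds and the ketone; the enol-ether character of C2=C3, the inertness of benzenoid rings to dichlorocarbene and the base-free carbene source should provide it, and the site of insertion is not in question because the furan has only these two carbons.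

Step 5
Reactants: 9 5,7-bis(benzyloxy)-4-[4-(benzyloxy)phenyl]-3-chloro-8-(3-phenylpropanoyl)chromenylium chloride
Product: 11 5,7-bis(benzyloxy)-4-[4-(benzyloxy)phenyl]-3-chloro-8-(3-phenylpropanoyl)-2H-chromen-2-one, via 2H-chromen-2-ol pseudobase 10 (not isolated)
Conditions: sat. aq NaHCO3, CH2Cl2, 0 °C; organic phase dried (Na2SO4); then activated MnO2 (15 equiv), CH2Cl2, rt
Reagents that add atoms: water, O
Why: Pseudobase formation followed by lactol-to-lactone oxidation, in which water adds to the unhindered oxocarbenium carbon C2 of the pyrylium and the resulting allylic hemiacetal is oxidised by MnO2, the fast quench into excess bicarbonate keeping cation and pseudobase from coexisting and disproportionating by hydride transfer.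

Step 6
Reactants: 11 5,7-bis(benzyloxy)-4-[4-(benzyloxy)phenyl]-3-chloro-8-(3-phenylpropanoyl)-2H-chromen-2-one
Product: 12 5,7-bis(benzyloxy)-4-[4-(benzyloxy)phenyl]-8-(3-phenylpropanoyl)-2H-chromen-2-one
Conditions: Pd(OAc)2 (5 mol %), 2-dicyclohexylphosphino-2',6'-dimethoxybiphenyl (10 mol %), HCO2Na (3 equiv), DMF, 80 °C
Reagents that add atoms: none
Why: Palladium-catalysed transfer hydrodehalogenation, in which zerovalent palladium inserts into the C3–Cl bond activated by the lactone carbonyl, formate delivers hydride by decarboxylation and reductive elimination forms C3–H, the homogeneous catalyst leaving the benzyl ethers, the ketone and the trisubstituted C3=C4 bond alone, which a dissolving-metal reduction might not.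

Step 7
Reactants: 12 5,7-bis(benzyloxy)-4-[4-(benzyloxy)phenyl]-8-(3-phenylpropanoyl)-2H-chromen-2-one
Product: 16 (4S)-5,7-bis(benzyloxy)-4-[4-(benzyloxy)phenyl]-8-(3-phenylpropanoyl)-3,4-dihydro-2H-chromen-2-one, via disodium (Z)-acrylate salt 13 (not isolated), via disodium (S)-propanoate salt 14 (not isolated), via (S)-hydroxy acid 15 (not isolated)
Conditions: NaOH (2.2 equiv), MeOH–THF–H2O, 50 °C; then [Rh(cod)2]BF4 (2 mol %), (2S,3S)-2,3-bis(diphenylphosphino)butane (2.2 mol %), H2 (20 bar), 50 °C; then aq HCl to pH 2, extraction; TsOH·H2O (cat.), toluene, 60 °C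
Reagents that add atoms: sodium hydroxide, [Na+].[OH-] (its oxygen enters the opened carboxylate and can remain as the lactone carbonyl oxygen after reclosure)
Why: Carboxylate-directed asymmetric hydrogenation as established for ring-opened 4-arylcoumarins, in which saponification gives the (Z)-β,β-diaryl acrylate whose carboxylate binds the cationic rhodium bisphosphine complex so that H2 is delivered to one face of C3=C4 and the chiral ligand sets C4, after which acid recloses the lactone on O1 only, because O5 is still benzylated.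

Step 8
Reactants: 16 (4S)-5,7-bis(benzyloxy)-4-[4-(benzyloxy)phenyl]-8-(3-phenylpropanoyl)-3,4-dihydro-2H-chromen-2-one
Product: 17 (4S)-5,7-dihydroxy-4-(4-hydroxyphenyl)-8-(3-phenylpropanoyl)-3,4-dihydro-2H-chromen-2-one
Conditions: H2 (1 atm), 10% Pd/C, EtOAc–THF, rt, stopped after uptake of three equivalents
Reagents that add atoms: none
Why: Heterogeneous hydrogenolysis of the three benzyl aryl ethers under neutral conditions in a non-nucleophilic solvent, which should leave the lactone closed (no migration of the acyl group to O5), the chelated electron-rich aryl ketone unreduced and the C4 stereocentre untouched, since C4 carries no hydrogenolysable bond.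

**Compound list**

1 | 3-phenyl-1-(2,4,6-trihydroxyphenyl)propan-1-one (2',4',6'-trihydroxydihydrochalcone) | O=C(CCc1ccccc1)c1c(O)cc(O)cc1O | starting material
2 | benzyl bromide | BrCc1ccccc1 | starting material
3 | 1-[2,4-bis(benzyloxy)-6-hydroxyphenyl]-3-phenylpropan-1-one | O=C(CCc1ccccc1)c1c(O)cc(OCc2ccccc2)cc1OCc1ccccc1 | intermediate
4 | 2-bromo-1-[4-(benzyloxy)phenyl]ethanone | O=C(CBr)c1ccc(OCc2ccccc2)cc1 | starting material
5 | 1-[2,4-bis(benzyloxy)-6-{2-[4-(benzyloxy)phenyl]-2-oxoethoxy}phenyl]-3-phenylpropan-1-one | O=C(CCc1ccccc1)c1c(OCC(=O)c2ccc(OCc3ccccc3)cc2)cc(OCc2ccccc2)cc1OCc1ccccc1 | intermediate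
6 | 1-{4,6-bis(benzyloxy)-3-[4-(benzyloxy)phenyl]-1-benzofuran-7-yl}-3-phenylpropan-1-one | O=C(CCc1ccccc1)c1c(OCc2ccccc2)cc(OCc2ccccc2)c2c(-c3ccc(OCc4ccccc4)cc3)coc12 | intermediate
7 | sodium trichloroacetate | [Na+].[O-]C(=O)C(Cl)(Cl)Cl | starting material
8 | 1-{4,6-bis(benzyloxy)-6b-[4-(benzyloxy)phenyl]-1,1-dichloro-1a,6b-dihydro-1H-cyclopropa[b][1]benzofuran-3-yl}-3-phenylpropan-1-one (racemic, not isolated) | O=C(CCc1ccccc1)c1c(OCc2ccccc2)cc(OCc2ccccc2)c2c1OC1C(Cl)(Cl)C21c1ccc(OCc2ccccc2)cc1 | intermediate
9 | 5,7-bis(benzyloxy)-4-[4-(benzyloxy)phenyl]-3-chloro-8-(3-phenylpropanoyl)chromenylium chloride (in solution possibly as its covalent C2 chloride) | Clc1c[o+]c2c(C(=O)CCc3ccccc3)c(OCc3ccccc3)cc(OCc3ccccc3)c2c1-c1ccc(OCc2ccccc2)cc1.[Cl-] | intermediate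
10 | 1-{5,7-bis(benzyloxy)-4-[4-(benzyloxy)phenyl]-3-chloro-2-hydroxy-2H-chromen-8-yl}-3-phenylpropan-1-one (racemic lactol, not isolated) | OC1Oc2c(C(=O)CCc3ccccc3)c(OCc3ccccc3)cc(OCc3ccccc3)c2C(c2ccc(OCc3ccccc3)cc2)=C1Cl | intermediate
11 | 5,7-bis(benzyloxy)-4-[4-(benzyloxy)phenyl]-3-chloro-8-(3-phenylpropanoyl)-2H-chromen-2-one | O=C1Oc2c(C(=O)CCc3ccccc3)c(OCc3ccccc3)cc(OCc3ccccc3)c2C(c2ccc(OCc3ccccc3)cc2)=C1Cl | intermediate
12 | 5,7-bis(benzyloxy)-4-[4-(benzyloxy)phenyl]-8-(3-phenylpropanoyl)-2H-chromen-2-one | O=C1C=C(c2ccc(OCc3ccccc3)cc2)c2c(OCc3ccccc3)cc(OCc3ccccc3)c(C(=O)CCc3ccccc3)c2O1 | intermediate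
13 | disodium (2Z)-3-[4-(benzyloxy)phenyl]-3-[4,6-bis(benzyloxy)-2-oxido-3-(3-phenylpropanoyl)phenyl]prop-2-enoate (not isolated) | [Na+].[Na+].[O-]C(=O)/C=C(/c1ccc(OCc2ccccc2)cc1)c1c([O-])c(C(=O)CCc2ccccc2)c(OCc2ccccc2)cc1OCc1ccccc1 | intermediate
14 | disodium (3S)-3-[4-(benzyloxy)phenyl]-3-[4,6-bis(benzyloxy)-2-oxido-3-(3-phenylpropanoyl)phenyl]propanoate (not isolated) | [Na+].[Na+].[O-]C(=O)C[C@@H](c1ccc(OCc2ccccc2)cc1)c1c([O-])c(C(=O)CCc2ccccc2)c(OCc2ccccc2)cc1OCc1ccccc1 | intermediate
15 | (3S)-3-[4-(benzyloxy)phenyl]-3-[4,6-bis(benzyloxy)-2-hydroxy-3-(3-phenylpropanoyl)phenyl]propanoic acid (not isolated) | OC(=O)C[C@@H](c1ccc(OCc2ccccc2)cc1)c1c(O)c(C(=O)CCc2ccccc2)c(OCc2ccccc2)cc1OCc1ccccc1 | intermediate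
16 | (4S)-5,7-bis(benzyloxy)-4-[4-(benzyloxy)phenyl]-8-(3-phenylpropanoyl)-3,4-dihydro-2H-chromen-2-one | O=C1C[C@@H](c2ccc(OCc3ccccc3)cc2)c2c(OCc3ccccc3)cc(OCc3ccccc3)c(C(=O)CCc3ccccc3)c2O1 | intermediate
17 | (4S)-5,7-dihydroxy-4-(4-hydroxyphenyl)-8-(3-phenylpropanoyl)-3,4-dihydro-2H-chromen-2-one | O=C1C[C@@H](c2ccc(O)cc2)c2c(O)cc(O)c(C(=O)CCc3ccccc3)c2O1 | target

**Step count**

Total: 8 steps. Longest linear sequence: 8 steps (1 to 17).

**Steps most likely to fail**

Step 4 (carbene ring expansion). The carbene may fail to add to the hindered, acyl-deactivated furan bond. Once formed, the pyrylium ion may be captured at C2 by trichloromethyl anion or trichloroacetate, or may lose an O-benzyl group to chloride at 85 °C. The fallback uses known chemistry and builds the coumarin ring without the benzofuran; it sets out from 3 and comes back at 12, bypassing steps 2 to 6. Commercial 1-(benzyloxy)-4-ethynylbenzene is lithiated (n-BuLi, THF, −78 °C) and carboxylated (CO2, then aq HCl) to 3-[4-(benzyloxy)phenyl]prop-2-ynoic acid F1. Steglich esterification of 3 with F1 (DCC, DMAP, CH2Cl2, 0 °C) should give 3,5-bis(benzyloxy)-2-(3-phenylpropanoyl)phenyl 3-[4-(benzyloxy)phenyl]prop-2-ynoate F2. Cationic gold (Ph3PAuCl with AgSbF6, ClCH2CH2Cl, rt) should then effect intramolecular 6-endo hydroarylation at the single free carbon ortho to the ester oxygen, giving 12 directly.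

Step 7 (asymmetric hydrogenation). Hydrogen uptake may be slow, or facial discrimination poor, because the 2,6-dioxygenated aryl group is twisted and crowds the alkene of the opened acrylate. Partial Z-to-E isomerisation of the acrylate in base would also erode selectivity. The fallback reduces the closed lactone with a chiral copper hydride instead; it sets out from 12 and comes back at 16. Conditions would be Cu(OAc)2·H2O (cat.), DTBM-SEGPHOS (antipode chosen by trial), (EtO)2MeSiH, t-BuOH, toluene, 0 °C to rt, an asymmetric conjugate reduction known for 4-arylcoumarins. Hydride goes to C4 of the planar enoate faster than to the hindered ketone. Any over-reduced lactol, 1-{(4S)-5,7-bis(benzyloxy)-4-[4-(benzyloxy)phenyl]-2-hydroxy-3,4-dihydro-2H-chromen-8-yl}-3-phenylpropan-1-one F3, is returned to 16 by oxidation (PhI(OAc)2, TEMPO cat., CH2Cl2).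

Step 5 (hydration and oxidation). Hydride transfer between unreacted cation and pseudobase may cause disproportionation. Oxidation may be slow if ring-chain tautomerism keeps the lactol concentration low, and the oxidant may attack the phenol freed in the open form. The fallback moves the oxidation to the open-chain tautomer and closes the ring afterwards; it sets out from 9 and comes back at 11. Hydrolysis of 9 as in step 5 gives 10 in equilibrium with (2E)-3-[4-(benzyloxy)phenyl]-3-[4,6-bis(benzyloxy)-2-hydroxy-3-(3-phenylpropanoyl)phenyl]-2-chloroprop-2-enal F4. Pinnick oxidation (NaClO2, NaH2PO4, 2-methyl-2-butene, t-BuOH–THF–H2O, 0 °C) should give (2E)-3-[4-(benzyloxy)phenyl]-3-[4,6-bis(benzyloxy)-2-hydroxy-3-(3-phenylpropanoyl)phenyl]-2-chloroprop-2-enoic acid F5. Its carboxyl group is cis to the phenol-bearing ring, so acid-catalysed lactonisation (TsOH·H2O cat., toluene, 60 °C) should close it to 11.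

**Further compounds**

F1 | step 4 | 3-[4-(benzyloxy)phenyl]prop-2-ynoic acid | OC(=O)C#Cc1ccc(OCc2ccccc2)cc1
F2 | step 4 | 3,5-bis(benzyloxy)-2-(3-phenylpropanoyl)phenyl 3-[4-(benzyloxy)phenyl]prop-2-ynoate | O=C(CCc1ccccc1)c1c(OC(=O)C#Cc2ccc(OCc3ccccc3)cc2)cc(OCc2ccccc2)cc1OCc1ccccc1
F3 | step 7 | 1-{(4S)-5,7-bis(benzyloxy)-4-[4-(benzyloxy)phenyl]-2-hydroxy-3,4-dihydro-2H-chromen-8-yl}-3-phenylpropan-1-one | OC1C[C@@H](c2ccc(OCc3ccccc3)cc2)c2c(OCc3ccccc3)cc(OCc3ccccc3)c(C(=O)CCc3ccccc3)c2O1
F4 | step 5 | (2E)-3-[4-(benzyloxy)phenyl]-3-[4,6-bis(benzyloxy)-2-hydroxy-3-(3-phenylpropanoyl)phenyl]-2-chloroprop-2-enal | O=C/C(Cl)=C(/c1ccc(OCc2ccccc2)cc1)c1c(O)c(C(=O)CCc2ccccc2)c(OCc2ccccc2)cc1OCc1ccccc1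
F5 | step 5 | (2E)-3-[4-(benzyloxy)phenyl]-3-[4,6-bis(benzyloxy)-2-hydroxy-3-(3-phenylpropanoyl)phenyl]-2-chloroprop-2-enoic acid | OC(=O)/C(Cl)=C(/c1ccc(OCc2ccccc2)cc1)c1c(O)c(C(=O)CCc2ccccc2)c(OCc2ccccc2)cc1OCc1ccccc1
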